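The spring flask is asked about at 280 min, later than the last autumn reading at 110 min, so the runs must be carried forward from their late end.

| flask | substrate | time |
|---|---|---|
| autumn | 100 mM |  |
| midnight | 150 mM |  |
| spring | 100 mM | 280 min |

| autumn run: time / min | autumn run: [target] / mM | midnight run: time / min | midnight run: [target] / mM |
|---|---|---|---|
| 3.9 | 0.2 | 3.9 | 0.8 |
| 12 | 0.3 | 12 | 1.2 |
| 23 | 3.5 | 23 | 5.2 |
| 36 | 7.3 | 36 | 11.4 |
| 52 | 13.2 | 52 | 21.5 |
| 69 | 21.2 | 69 | 33.9 |
| 89 | 31.8 | 89 | 49.2 |
| 110 | 41.2 | 110 | 64.7 |

(readings scatter by 0.5 mM)

* apparent order in [substrate] of the starting rate, round the charge of the autumn run (the rate where two percent of its substrate have turned into target) (one fixed amount of target, the same in the runs compared)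
* target in the spring run at 280 min, as a share of the substrate charged

- Overall: substrate -> target.
- Constant volume, constant temperature.
- An order is taken over about fifteen percent of the charge, up and down.

The spring flask has the same charge as the autumn run, so the reckoning here continues the autumn run. It follows f, the share of the charge not yet target, which is 58.8% at 110 min in the autumn run. Over the last autumn interval c(target) rises on average at 0.448 mM min⁻¹, while at mid-interval 63.5 mM is not yet target. Their ratio is the clearing constant, the part of what is not yet target that becomes target each minute: 0.00705 min⁻¹. Held steady to 280 min in the spring flask, it leaves f at 17.7%, so 82.3% is target.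

The weak link is that slope, which rests on two readings 21.0 min apart. Taken instead from ln f of the autumn run between 69 min and 110 min, the constant reads 0.00714 min⁻¹, and the spring share made becomes 82.5%. That is the reckoning to commit to.

The forecast stands higher, at 90%, with an order of 0.75, noting that “the latest rates have flattened”.

The spring flask gives 86.9% at 280 min. The order round the autumn charge comes to 0.61, with the midnight rate 1.3 times the autumn rate at equal target made.

    substrate → intermediate (0.01410 min⁻¹)
    intermediate → target (0.009300 min⁻¹)
    substrate + target → 2 target (0.09900 M⁻¹ min⁻¹)

The spring value of f, 13.1% at 280 min, held against the autumn reading of f at 110 min, gives a clearing constant of 0.00882 min⁻¹, higher than 0.00705 min⁻¹. On the midnight run, with shares of its own charge, 0.00705 min⁻¹ gives 57.5 min from a quarter made to half made, and the midnight run takes 50.4 min.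

The earlier runs and the new flask were generated by integration for an exercise, noise included.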